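**Retrosynthetic overview**

1. Numbering: C1, C2, C3 are the ester-bearing carbons (C1 angelate next to C11Me2, C2 acetate, C3 angelate next to C4); C4 = C(Me); C5 = CH next to the C6 ketone; C7=C8(Me) = enone olefin; C9, C10 = the other cyclobutane CH groups; C11 = CMe2.
2. Feature: the cyclobutane C4–C5–C10–C9 is bridged twice. C5/C9 carry the enone bridge C6–C7–C8 (six-membered ring). The 1,3-carbons C4/C10 carry C3–C2–C1–C11 on the opposite face (seven-membered ring). This is the pattern left when a four-atom unit adds across the central C4–C10 bond of a bridged bicyclo[1.1.0]butane.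
3. Late stage: the esters come from a triol; the C2/C3 diol from OsO4 addition to a C2=C3 olefin anti to C1–O; C1–O from the enol silane left by the annulation. The enone comes from the plain C7=C8 olefin (singlet-oxygen ene, MeLi, oxidative transposition, which also brings in the C8 methyl). C10–H comes from Barton decarboxylation of the activating ester.
4. Key disconnection: C3–C4 and C10–C11, a formal (4+3) of silyloxydiene 16 (from mesityl oxide) with the bridged bicyclobutane ester 13.
5. 13 comes from cyclohexa-1,4-diene by dibromocarbene addition, carbenoid C–H insertion, two bridgehead lithiations (MeI, allyl chloroformate) and resolution. Ring order: six-membered ring (bought), then bicyclobutane, then seven-membered ring.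

Key step: step 7

Assumption: racemic intermediates (8, 9, 11, 12) are drawn as the enantiomer that is carried on; the enantiomer of 12 kept in step 5 is identified by VCD or by X-ray of a later crystalline derivative.
Design remark: both ring methyls are introduced late (C4–Me by bridgehead lithiation, C8–Me after the annulation). Carbenoid C–H insertion in a 1-methyl-7,7-dibromonorcarene is not reliably directed to the CH2 next to the methyl-bearing carbon and would tend to put that methyl on a lateral bicyclobutane carbon. A disubstituted bridge olefin is also a poorer internal nucleophile toward the C4 cation of the key step.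
Assumption: the Shi epoxidation in step 8 follows its usual facial sense for 1-substituted cycloalkenes, so the L-fructose-derived ketone gives the S configuration at C1; if the sense is reversed, the D-fructose-derived ketone is used.

**Route**

Step 1
Reactants: 1 cyclohexa-1,4-diene; 2 bromoform
Product: 3 cis-7,7-dibromobicyclo[4.1.0]hept-3-ene
Conditions: KOtBu, pentane, −10 → 0 °C (1 in excess)
Reagents that add atoms: bromoform, BrC(Br)Br
Why: Dibromocarbene from α-elimination adds once to one of the two equivalent cis olefins in a (2+1) cycloaddition; excess diene suppresses the bis-adduct and only the cis ring fusion is possible.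

Step 2
Reactants: 3 cis-7,7-dibromobicyclo[4.1.0]hept-3-ene; 4 methyllithium
Product: 6 tricyclo[4.1.0.0(2,7)]hept-3-ene, via carbenoid 5 (not isolated)
Conditions: MeLi, Et2O, −40 → 0 °C
Reagents that add atoms: none
Why: Li–Br exchange gives the carbenoid, whose cyclopropylidene inserts into the neighbouring allylic C–H bond (1,3-C–H insertion) to close the bicyclobutane; the two allylic CH2 groups are equivalent by symmetry, so a single achiral hydrocarbon should form.

Step 3
Reactants: 6 tricyclo[4.1.0.0(2,7)]hept-3-ene; 7 iodomethane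
Product: 9 rac-1-methyltricyclo[4.1.0.0(2,7)]hept-3-ene, via bridgehead lithium compound 8 (not isolated)
Conditions: n-BuLi, TMEDA, Et2O, rt; MeI, −78 °C → rt
Reagents that add atoms: iodomethane, CI
Why: The bicyclobutane bridgehead C–H (high s-character) is the kinetically most acidic site and is lithiated and methylated (bridgehead lithiation/alkylation); the two bridgeheads are enantiotopic, so 9 is racemic, and the methylated carbon becomes C4.

Step 4
Reactants: 9 rac-1-methyltricyclo[4.1.0.0(2,7)]hept-3-ene; 10 allyl chloroformate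
Product: 12 rac-prop-2-enyl 7-methyltricyclo[4.1.0.0(2,7)]hept-3-ene-1-carboxylate, via bridgehead lithium compound 11 (not isolated)
Conditions: n-BuLi, TMEDA, Et2O, rt; then added to 10 in THF, −78 °C
Reagents that add atoms: allyl chloroformate, C=CCOC(=O)Cl
Why: Lithiation at the only remaining bicyclobutane C–H (future C10) and inverse-addition acylation give the ester-activated bicyclobutane; no new stereo element arises.

Step 5
Reactants: 12 rac-prop-2-enyl 7-methyltricyclo[4.1.0.0(2,7)]hept-3-ene-1-carboxylate
Product: 13 prop-2-enyl 7-methyltricyclo[4.1.0.0(2,7)]hept-3-ene-1-carboxylate as the single enantiomer with the olefinic bridge carbon on the future C9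
Conditions: preparative SFC, amylose tris(3,5-dimethylphenylcarbamate) phase, CO2/i-PrOH
Reagents that add atoms: none
Why: Resolution by chromatography on a chiral stationary phase; the two enantiomers differ only in which lateral carbon carries the olefinic end of the bridge, and the one matching the target cage is kept.

Step 6
Reactants: 14 mesityl oxide
Product: 16 2-(tert-butyldimethylsilyloxy)-4-methylpenta-1,3-diene, via lithium dienolate 15 (not isolated)
Conditions: LiN(i-Pr)2, THF, −78 °C; TBSCl, DMPU, −78 °C → rt
Reagents that add atoms: tert-butyldimethylsilyl chloride, CC(C)(C)[Si](C)(C)Cl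
Why: Kinetic deprotonation of the α′-methyl group gives the cross-conjugated dienolate, which is O-silylated (kinetic enolate silylation) to the 2-silyloxydiene.

Step 7
Reactants: 13 prop-2-enyl 7-methyltricyclo[4.1.0.0(2,7)]hept-3-ene-1-carboxylate (single enantiomer); 16 2-(tert-butyldimethylsilyloxy)-4-methylpenta-1,3-diene
Product: 17 tricyclic enol silane (C1=C2 with OTBS on C2; C3H2; C4–Me; C6H2–C7H=C8H bridge; C10–CO2allyl; C11Me2)
Conditions: Sc(OTf)3 (10 mol%), 4 Å MS, CH2Cl2, −40 → 0 °C; Et3N quench
Reagents that add atoms: none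
Why: Proposed new method: Sc(OTf)3 bound to the C10 ester should heterolyse the strained C4–C10 bond toward a tertiary, methyl-stabilised C4 cation and a scandium ester enolate at C10; the CH2 terminus of 16 (C3) adds to C4 in a Mukaiyama-type step, and the enolate then adds to C11 of the silyl-activated β,β-dimethyl enone, leaving the C1=C2 enol silane. The closest known reaction type is the Lewis-acid-catalysed formal (4+3) cycloaddition of acyl bicyclo[1.1.0]butanes with silyl dienol ethers to bicyclo[4.1.1]octanes, which has not been shown on a bridged (tricyclo[4.1.0.0(2,7)]heptene) or bridgehead-methyl bicyclobutane. The seven-membered ring closes by a 7-endo-trig Michael addition that joins two fully substituted carbons, paid for by the strain released. C4 and C10 are the only new stereocentres and both are fixed by the cage: a four-atom bridge can span them only on the convex face, which turns the methyl and ester groups toward the C6–C8 bridge. The step needs C3 to enter C4 on that convex face (front-side capture of a cation, not the invertive rear attack usual for anionic nucleophiles and radicals) and needs C–C bonding before any silyl transfer to the enolate. The tertiary C4 with its rear covered by the methyl group, the cation-like opening under Sc(OTf)3 and the bulky silyl group should secure this; a wrong-face adduct cannot cyclise and would be separable.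

Step 8
Reactants: 17 tricyclic enol silane
Product: 19 α-hydroxy ketone ((1S)-C1–OH; C2=O), via silyloxy epoxide 18 (not isolated)
Conditions: L-fructose-derived Shi ketone (30 mol%), KHSO5, K2CO3, Bu4NHSO4, MeCN/CH2(OMe)2, aq. Na2B4O7 buffer (pH 10.5), 0 °C; then Et3N·3HF, THF, 0 °C
Reagents that add atoms: potassium peroxymonosulfate KHSO5, [K+].[O-]S(=O)(=O)OO
Why: Shi asymmetric epoxidation of the electron-rich trisubstituted enol silane, followed by desilylative opening of the silyloxy epoxide (Rubottom-type oxidation), should give the ketol; the tether lies close to a local mirror plane of the cage, so the face is set by the chiral dioxirane and not by the substrate.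

Step 9
Reactants: 19 α-hydroxy ketone
Product: 20 C1 tert-butyldimethylsilyl ether of 19
Conditions: TBSOTf, 2,6-lutidine, CH2Cl2, −78 → 0 °C
Reagents that add atoms: tert-butyldimethylsilyl triflate, CC(C)(C)[Si](C)(C)OS(=O)(=O)C(F)(F)F
Why: Silyl triflate silylation of the hindered secondary alcohol is much faster than enolisation of the ketone at low temperature and blocks C1–OH for the base and organolithium steps that follow.

Step 10
Reactants: 20 C1 silyl ether ketone
Product: 22 C2=C3 enol triflate, via potassium enolate 21 (not isolated)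
Conditions: KN(SiMe3)2, THF, −78 °C; PhNTf2, −78 → −20 °C
Reagents that add atoms: N-phenylbis(trifluoromethanesulfonimide), O=S(=O)(N(c1ccccc1)S(=O)(=O)C(F)(F)F)C(F)(F)F
Why: Kinetic deprotonation should take place at the C3 methylene and not at the hindered, oxygen-bearing C1–H, and O-triflation of the enolate then fixes the olefin at C2=C3 (regioselective enol triflate formation).

Step 11
Reactants: 22 C2=C3 enol triflate
Product: 23 carboxylic acid (C1–OTBS; C2=C3; C10–CO2H)
Conditions: Pd(OAc)2 (5 mol%), PPh3, HCO2H, Et3N, DMF, 60 °C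
Reagents that add atoms: none
Why: Zerovalent palladium inserts into the vinyl C–OTf bond and formate delivers hydride (palladium-catalysed formate reduction of an enol triflate). The same catalyst ionises the allyl ester and formate reduces the π-allyl complex (Tsuji–Trost deallylation), freeing the hindered C10 acid without attack at its carbonyl.

Step 12
Reactants: 23 carboxylic acid
Product: 26 diene (C1–OTBS; C2=C3; C10–H; C6H2–C7H=C8H), via acid chloride 24 (not isolated), via thiohydroxamate ester 25 (not isolated)
Conditions: 1-chloro-N,N,2-trimethylprop-1-en-1-amine, CH2Cl2, 0 °C → rt; then NaC5H4NOS (sodium 2-thioxopyridin-1-olate), DMAP (cat.), t-BuSH, toluene, visible light, rt → 80 °C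
Reagents that add atoms: none
Why: Barton decarboxylation: photolysis of the thiohydroxamate ester releases the C10 cyclobutyl radical, which takes hydrogen from the thiol; the cage allows only one configuration at C10, with H toward the C6–C8 bridge.

Step 13
Reactants: 26 diene; 27 acetic anhydride
Product: 29 enone (C8=O; C6=C7), via allylic hydroperoxide 28 (not isolated)
Conditions: O2, tetraphenylporphyrin (cat.), visible light, Ac2O, pyridine, DMAP (cat.), CH2Cl2, 0 °C → rt
Reagents that add atoms: dioxygen, O=O
Why: Schenck ene reaction of singlet oxygen at the bridge olefin can only abstract hydrogen from C6 (C9–H is a bridgehead), so oxygen goes to C8 and the olefin moves to C6=C7; acetylation and elimination in the same flask (Kornblum–DeLaMare type) give the enone. The tether olefin has no reactive allylic hydrogen (C4 is quaternary, C1–H is geminal to the silyloxy group).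

Step 14
Reactants: 29 enone; 4 methyllithium
Product: 30 tertiary allylic alcohol (C8(OH)(Me); C6=C7)
Conditions: MeLi, Et2O, −78 °C; aq. NH4Cl
Reagents that add atoms: methyllithium, [Li]C
Why: 1,2-Addition of MeLi to the enone carbonyl, from the face away from the C4 methyl group, brings in the C8 methyl carbon; the carbinol configuration is lost in the next step.

Step 15
Reactants: 30 tertiary allylic alcohol
Product: 31 enone (C6=O; C7=C8(Me))
Conditions: [C5H5NH][CrO3Cl] (pyridinium chlorochromate), 4 Å MS, CH2Cl2, rt
Reagents that add atoms: none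
Why: Babler–Dauben oxidative transposition: the tertiary allylic chromate ester undergoes a [3,3] shift to C6 and is oxidised there, giving the C6 ketone conjugated with the C7=C8(Me) olefin.

Step 16
Reactants: 31 enone
Product: 32 diol (C2–OH and C3–OH cis to each other and trans to C1–OTBS)
Conditions: OsO4 (5 mol%), N-methylmorpholine N-oxide, acetone/H2O, rt
Reagents that add atoms: OsO4 (catalytic oxygen carrier), O=[Os](=O)(=O)=O; N-methylmorpholine N-oxide, C[N+]1([O-])CCOCC1; water, O
Why: Upjohn dihydroxylation of the isolated C2=C3 olefin should be faster than attack on the electron-poor trisubstituted enone olefin; OsO4 adds syn on the face anti to the allylic C1 silyloxy group (Kishi's rule), which sets C2 and C3.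

Step 17
Reactants: 32 diol
Product: 33 triol (C1–OH; C2–OH; C3–OH)
Conditions: HF·pyridine, THF/pyridine, 0 °C → rt
Reagents that add atoms: none
Why: Fluoride-mediated cleavage of the silyl ether under mildly acidic conditions, which the enone and the cage should tolerate.

Step 18
Reactants: 33 triol; 27 acetic anhydride
Product: 34 C2 monoacetate
Conditions: Ac2O (1.1 equiv), 2,4,6-collidine, CH2Cl2, −20 → 0 °C
Reagents that add atoms: acetic anhydride, CC(=O)OC(C)=O
Why: Kinetic acylation of the least hindered hydroxyl: C2–OH lies between two CH(OH) carbons, whereas C1–OH and C3–OH each adjoin a quaternary carbon (C11, C4).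

Step 19
Reactants: 34 C2 monoacetate; 35 angelic acid
Product: 36 target CNP0335415.1 (C1 and C3 angelates; C2 acetate)
Conditions: angelic acid, 2,4,6-trichlorobenzoyl chloride, Et3N, toluene, rt; then 34, 80 °C
Reagents that add atoms: angelic acid, C/C=C(/C)C(=O)O
Why: Yamaguchi esterification through the mixed anhydride of angelic acid acylates hindered secondary alcohols and is the usual way to keep the Z olefin from isomerising to the tiglate; both remaining hydroxyls are esterified.

**Compound list**

1 | cyclohexa-1,4-diene | C1=CCC=CC1 | starting material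
2 | bromoform | BrC(Br)Br | starting material
3 | cis-7,7-dibromobicyclo[4.1.0]hept-3-ene | BrC1(Br)[C@H]2CC=CC[C@@H]12 | intermediate
4 | methyllithium | [Li]C | starting material
5 | 7-bromo-7-lithiobicyclo[4.1.0]hept-3-ene (carbenoid) | [Li]C1(Br)[C@H]2CC=CC[C@@H]12 | intermediate (not isolated)
6 | tricyclo[4.1.0.0(2,7)]hept-3-ene (achiral; central carbons = future C4 and C10) | [C@@H]12[C@H]3CC=C[C@@H]1[C@@H]23 | intermediate
7 | iodomethane | CI | starting material
8 | 1-lithiotricyclo[4.1.0.0(2,7)]hept-3-ene (racemic) | [C@@H]12[C@H]3CC=C[C@@H]1[C@@]23[Li] | intermediate (not isolated)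
9 | rac-1-methyltricyclo[4.1.0.0(2,7)]hept-3-ene (methyl on central carbon C4) | [C@@H]12[C@H]3CC=C[C@@H]1[C@@]23C | intermediate
10 | allyl chloroformate | C=CCOC(=O)Cl | starting material
11 | 7-lithio-1-methyltricyclo[4.1.0.0(2,7)]hept-3-ene (racemic) | [Li][C@@]12[C@H]3CC=C[C@@H]1[C@@]23C | intermediate (not isolated)
12 | rac-prop-2-enyl 7-methyltricyclo[4.1.0.0(2,7)]hept-3-ene-1-carboxylate | C=CCOC(=O)[C@@]12[C@H]3CC=C[C@@H]1[C@@]23C | intermediate
13 | prop-2-enyl 7-methyltricyclo[4.1.0.0(2,7)]hept-3-ene-1-carboxylate, single enantiomer (C4–Me; C10–CO2allyl; C8 on C9; C6H2 on C5) | C=CCOC(=O)[C@@]12[C@H]3CC=C[C@@H]1[C@@]23C | intermediate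
14 | mesityl oxide | CC(=O)C=C(C)C | starting material
15 | lithium 4-methylpenta-1,3-dien-2-olate | [Li]OC(=C)C=C(C)C | intermediate (not isolated)
16 | 2-(tert-butyldimethylsilyloxy)-4-methylpenta-1,3-diene | C=C(O[Si](C)(C)C(C)(C)C)C=C(C)C | intermediate
17 | tricyclic enol silane (C1=C2–OTBS; C4–Me and C10–CO2allyl syn to the C6–C8 bridge) | C1=C(O[Si](C)(C)C(C)(C)C)C[C@@]2(C)[C@@H]3CC=C[C@H]2[C@]3(C(=O)OCC=C)C1(C)C | intermediate
18 | C1,C2-silyloxy epoxide of 17 | O1[C@@H]2[C@@]1(O[Si](C)(C)C(C)(C)C)C[C@@]3(C)[C@@H]4CC=C[C@H]3[C@]4(C(=O)OCC=C)C2(C)C | intermediate (not isolated)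
19 | α-hydroxy ketone ((1S)-C1–OH; C2=O) | O[C@@H]1C(=O)C[C@@]2(C)[C@@H]3CC=C[C@H]2[C@]3(C(=O)OCC=C)C1(C)C | intermediate
20 | C1 tert-butyldimethylsilyl ether of 19 | CC(C)(C)[Si](C)(C)O[C@@H]1C(=O)C[C@@]2(C)[C@@H]3CC=C[C@H]2[C@]3(C(=O)OCC=C)C1(C)C | intermediate
21 | potassium C2(O)=C3 enolate of 20 | CC(C)(C)[Si](C)(C)O[C@@H]1C([O-])=C[C@@]2(C)[C@@H]3CC=C[C@H]2[C@]3(C(=O)OCC=C)C1(C)C.[K+] | intermediate (not isolated)
22 | C2=C3 enol triflate | CC(C)(C)[Si](C)(C)O[C@@H]1C(OS(=O)(=O)C(F)(F)F)=C[C@@]2(C)[C@@H]3CC=C[C@H]2[C@]3(C(=O)OCC=C)C1(C)C | intermediate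
23 | carboxylic acid (C1–OTBS; C2=C3; C10–CO2H) | CC(C)(C)[Si](C)(C)O[C@@H]1C=C[C@@]2(C)[C@@H]3CC=C[C@H]2[C@]3(C(=O)O)C1(C)C | intermediate
24 | acid chloride of 23 | CC(C)(C)[Si](C)(C)O[C@@H]1C=C[C@@]2(C)[C@@H]3CC=C[C@H]2[C@]3(C(=O)Cl)C1(C)C | intermediate (not isolated)
25 | O-acyl thiohydroxamate (Barton ester) of 23 | CC(C)(C)[Si](C)(C)O[C@@H]1C=C[C@@]2(C)[C@@H]3CC=C[C@H]2[C@]3(C(=O)On4ccccc4=S)C1(C)C | intermediate (not isolated)
26 | diene (C1–OTBS; C2=C3; C10–H; C6H2–C7H=C8H) | CC(C)(C)[Si](C)(C)O[C@@H]1C=C[C@@]2(C)[C@@H]3CC=C[C@H]2[C@@H]3C1(C)C | intermediate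
27 | acetic anhydride | CC(=O)OC(C)=O | starting material
28 | allylic hydroperoxide (C8–OOH on the C10 side; C6=C7) | CC(C)(C)[Si](C)(C)O[C@@H]1C=C[C@@]2(C)[C@@H]3C=C[C@@H](OO)[C@H]2[C@@H]3C1(C)C | intermediate (not isolated)
29 | enone (C8=O; C6=C7) | CC(C)(C)[Si](C)(C)O[C@@H]1C=C[C@@]2(C)[C@@H]3C=CC(=O)[C@H]2[C@@H]3C1(C)C | intermediate
30 | tertiary allylic alcohol (C8(OH)(Me), methyl on the C10 side; C6=C7) | CC(C)(C)[Si](C)(C)O[C@@H]1C=C[C@@]2(C)[C@@H]3C=C[C@](C)(O)[C@H]2[C@@H]3C1(C)C | intermediate
31 | enone (C6=O; C7=C8(Me)) | CC(C)(C)[Si](C)(C)O[C@@H]1C=C[C@@]2(C)[C@@H]3C(=O)C=C(C)[C@H]2[C@@H]3C1(C)C | intermediate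
32 | diol (C2–OH, C3–OH; C1–OTBS) | CC(C)(C)[Si](C)(C)O[C@@H]1[C@@H](O)[C@@H](O)[C@@]2(C)[C@@H]3C(=O)C=C(C)[C@H]2[C@@H]3C1(C)C | intermediate
33 | triol | O[C@@H]1[C@@H](O)[C@@H](O)[C@@]2(C)[C@@H]3C(=O)C=C(C)[C@H]2[C@@H]3C1(C)C | intermediate
34 | C2 monoacetate | O[C@@H]1[C@@H](OC(C)=O)[C@@H](O)[C@@]2(C)[C@@H]3C(=O)C=C(C)[C@H]2[C@@H]3C1(C)C | intermediate
35 | angelic acid ((Z)-2-methylbut-2-enoic acid) | C/C=C(/C)C(=O)O | starting material
36 | CNP0335415.1 | C/C=C(/C)C(=O)O[C@@H]1[C@@H](OC(C)=O)[C@@H](OC(=O)/C(C)=C\C)[C@@]2(C)[C@@H]3C(=O)C=C(C)[C@H]2[C@@H]3C1(C)C | target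

**Step count**

Total: 19 steps. Longest linear sequence: 18 steps (steps 1–5, then 7–19); step 6 is a one-step side branch.

**Steps most likely to fail**

Step 7 (proposed new method). What may go wrong: the first C–C bond may form at the rear of C4 with inversion, which places the new chain on the bridge side so that ring closure is impossible. The Lewis acid may also isomerise the bridged bicyclobutane before it is trapped, or silyl transfer to the C10 enolate may end the sequence at an open-chain adduct.
Fallback, by known reactions, sets out from 6 and comes back at 26. It swaps the roles of methyl and side chain so that the invertive course of cuprate openings works in favour of the target. Bridgehead lithiation of 6 and alkylation with 2-methoxyallyl bromide should give rac-1-(2-methoxyprop-2-enyl)tricyclo[4.1.0.0(2,7)]hept-3-ene F1. A second lithiation and acylation with N-methoxy-N-methylacetamide give the acetyl bicyclobutane F2, which is resolved as in step 5. Me2CuLi opens F2 by homoconjugate addition: methyl enters C4 from the rear and ends syn to the bridge, the side chain is turned to the convex face, and acidic work-up unmasks the diketone F3. Pyrrolidine/AcOH then effects an aldol condensation through the enamine of the unbranched methyl ketone; C10 epimerises through its enol and only the epimer with acetyl on the convex face can close, so the cycloheptenone F4 (C1=C11) should result. Conjugate addition of Me2CuLi with TBSCl trapping installs the second C11 methyl and gives the C1=C2 enol silane F5, the C10–H analogue of 17. The conditions of steps 8, 9 and 10 turn F5 into the ketol F6, its silyl ether F7 and the enol triflate F8. The formate reduction of step 11 then gives 26 directly, with no ester to cleave and no decarboxylation.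

Step 13. What may go wrong: the ene reaction of singlet oxygen with the cis-disubstituted bridge olefin may be too slow, so that photo-oxidation at the tether olefin or over-oxidation competes.
Fallback sets out from 26 and comes back at 31; the C8 methyl is introduced by conjugate addition instead of 1,2-addition and transposition. SeO2/t-BuOOH hydroxylates the allylic C6 methylene without moving the olefin (ene reaction, then [2,3] shift) to give the allylic alcohol F9, and Dess–Martin periodinane gives the enone F10 (C6=O; C7=C8H). Me2CuLi with Me3SiCl adds methyl to C8 from the C10 side and gives the silyl enol ether F11. Saegusa oxidation with Pd(OAc)2 in MeCN restores the C7=C8 olefin and gives 31.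

Step 19. What may go wrong: acylation of the two hindered hydroxyls may be slow enough at 80 °C for the activated angelate to isomerise to the tiglate or for the C2 acetate to migrate.
Fallback sets out from 34 and comes back at 36; the Z olefins are built on the molecule instead of being carried in. Both hydroxyls are esterified with the unhindered 2-[bis(2,2,2-trifluoroethoxy)phosphoryl]propanoic acid (DCC, DMAP) to give the bis-phosphonate F12. Still–Gennari olefination with acetaldehyde (KN(SiMe3)2, 18-crown-6, THF, −78 °C) then forms both (Z)-2-methylbut-2-enoates and gives 36.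

**Further compounds**

F1 | step 7 | rac-1-(2-methoxyprop-2-enyl)tricyclo[4.1.0.0(2,7)]hept-3-ene | [C@@H]12[C@H]3CC=C[C@@H]1[C@@]23CC(=C)OC
F2 | step 7 | 1-[7-(2-methoxyprop-2-enyl)tricyclo[4.1.0.0(2,7)]hept-3-en-1-yl]ethanone (resolved) | CC(=O)[C@@]12[C@H]3CC=C[C@@H]1[C@@]23CC(=C)OC
F3 | step 7 | diketone (C4: Me syn to the bridge, CH2C(=O)CH3 on the convex face; C10: H, acetyl; formed with its C10 epimer) | CC(=O)C[C@@]1(C)[C@@H]2CC=C[C@H]1[C@@H]2C(C)=O
F4 | step 7 | cycloheptenone (C2=O; C1=C11(Me); C10–H) | O=C1C[C@@]2(C)[C@@H]3CC=C[C@H]2[C@@H]3C(C)=C1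
F5 | step 7 | C10–H analogue of 17 (C1=C2–OTBS; C11Me2) | C1=C(O[Si](C)(C)C(C)(C)C)C[C@@]2(C)[C@@H]3CC=C[C@H]2[C@@H]3C1(C)C
F6 | step 7 | C10–H analogue of 19 (ketol) | O[C@@H]1C(=O)C[C@@]2(C)[C@@H]3CC=C[C@H]2[C@@H]3C1(C)C
F7 | step 7 | C10–H analogue of 20 (C1–OTBS ketone) | CC(C)(C)[Si](C)(C)O[C@@H]1C(=O)C[C@@]2(C)[C@@H]3CC=C[C@H]2[C@@H]3C1(C)C
F8 | step 7 | C10–H analogue of 22 (enol triflate) | CC(C)(C)[Si](C)(C)O[C@@H]1C(OS(=O)(=O)C(F)(F)F)=C[C@@]2(C)[C@@H]3CC=C[C@H]2[C@@H]3C1(C)C
F9 | step 13 | allylic alcohol (C6–OH on the C10 side; C7=C8) | CC(C)(C)[Si](C)(C)O[C@@H]1C=C[C@@]2(C)[C@@H]3[C@@H](O)C=C[C@H]2[C@@H]3C1(C)C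
F10 | step 13 | enone (C6=O; C7=C8H) | CC(C)(C)[Si](C)(C)O[C@@H]1C=C[C@@]2(C)[C@@H]3C(=O)C=C[C@H]2[C@@H]3C1(C)C
F11 | step 13 | trimethylsilyl enol ether (C6(OSiMe3)=C7; C8–Me on the C10 side) | CC(C)(C)[Si](C)(C)O[C@@H]1C=C[C@@]2(C)[C@@H]3C(O[Si](C)(C)C)=C[C@@H](C)[C@H]2[C@@H]3C1(C)C
F12 | step 19 | C1,C3-bis[2-(bis(2,2,2-trifluoroethoxy)phosphoryl)propanoate] of 34 (mixture at the phosphonate α-carbons) | CC(C(=O)O[C@@H]1[C@@H](OC(C)=O)[C@@H](OC(=O)C(C)P(=O)(OCC(F)(F)F)OCC(F)(F)F)[C@@]2(C)[C@@H]3C(=O)C=C(C)[C@H]2[C@@H]3C1(C)C)P(=O)(OCC(F)(F)F)OCC(F)(F)F
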